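The readings were generated by integration with made-up constants, and the scatter is random.

I left two flasks on the bench. Each holds L at 0.40 M, and X replaces a ligand in L to give Z, then a second one in Z to give D; E appears beside Z. Both are read at 4.0 min.

| setting | Thursday's | Tuesday's | Wednesday's | beta | gamma |
|---|---|---|---|---|---|
| L | 0.40 M | 0.40 M | 0.40 M | 0.40 M | 0.40 M |
| X | 1.2 equiv | 1.6 equiv | 2 equiv | 1.10 equiv | 2.10 equiv |
| remark | run made earlier | run made earlier | run made earlier |  |  |
| time |  |  |  | 4.0 min | 4.0 min |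

| run | time / s | E / % | L / % | Z / % | D / % |
|---|---|---|---|---|---|
| Thursday's | 10.0 | 1.7 | 74.6 | 22.9 | 1.4 |
| Thursday's | 30.0 | 5.8 | 53.8 | 36.3 | 3.6 |
| Thursday's | 60.0 | 8.5 | 39.9 | 45.1 | 6.4 |
| Thursday's | 80.0 | 7.8 | 33.0 | 46.9 | 13.5 |
| Thursday's | 120 | 8.1 | 25.0 | 50.5 | 13.7 |
| Tuesday's | 25.0 | 5.6 | 46.7 | 41.0 | 4.4 |
| Tuesday's | 50.0 | 7.8 | 29.8 | 49.1 | 12.0 |
| Tuesday's | 80.0 | 9.1 | 22.0 | 51.1 | 18.8 |
| Tuesday's | 90.0 | 9.3 | 18.7 | 52.2 | 20.9 |
| Tuesday's | 120 | 8.3 | 11.3 | 52.4 | 25.7 |
| Wednesday's | 10.0 | 6.9 | 60.8 | 29.9 | 2.3 |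
| Wednesday's | 20.0 | 6.2 | 44.2 | 43.7 | 6.8 |
| Wednesday's | 30.0 | 8.5 | 33.7 | 47.9 | 11.6 |
| Wednesday's | 60.0 | 9.5 | 18.9 | 52.2 | 20.7 |
| Wednesday's | 120 | 9.2 | 8.6 | 47.3 | 36.2 |

(each reading ± 1 percentage point)

- what was read earlier has a scatter of 1 percentage point, one standard deviation

* which of these there is most of at the end, counted by the L in it, beta (Z / D / L / E)
* which of these there is most of at the end, counted by the L in it, gamma (Z / D / L / E)
* the largest of these amounts at the end, in percent of the L charged, beta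
* the largest of these amounts at the end, in percent of the L charged, gamma

The columns of each run add up to about the L charged, within the scatter. So every L lost has cost one X, and every D a second. I named the allowance the equivalents of X beyond one per L charged: 0.100 in beta, 1.10 in gamma. Once X is gone, D minus L, in percent of the L charged, equals the allowance.

So I asked first where each flask must stop. Beta's allowance of 0.100 is smaller than the 0.200 of Thursday's run, and that run showed Z at 50.5% against D at 13.7% after 120 s, so I expected Z to lead beta. Gamma's is more than one, so it can end as D, and the question is how far it gets. Wednesday's run, at 2 equiv, showed D at 36.2% after 120 s, half of the time. I committed to D leading gamma.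

The forecast gave Z at 48% in beta, with “X is nearly used up”, and D at 56% in gamma.

The flasks gave Z at 52.3% in beta and D at 58.2% in gamma.

    L + X → G + Z (k = 0.0820 M⁻¹ s⁻¹)
    Z ⇌ E (K = 0.170, k = 0.0480 s⁻¹)
    X ⇌ J (K = 0.630, k = 0.0350 s⁻¹)
    Z + X → G + D (k = 0.0260 M⁻¹ s⁻¹)

After 40.0 min, with X at 0%, beta's D minus L stood at 10 percentage points, its allowance in percent, while gamma reached D 96.7%. In gamma, Z was made 2.55 times faster than it was used up at 0.236 min, but by 4.00 min making over using had fallen to 0.249. Gamma's recipe at 0.10 M of L has the same allowance, yet at 4.00 min it held more Z, 52.5%, than D, 21.1%.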